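**Strategy.** The route rests on cutting the C6–CH2 bond between ring A of the flavanone and ring F, the first phenol ring of the three-ring side chain. Because that CH2 is ortho to the ring F hydroxyl, it is an ortho-quinone methide in disguise; because C6 lies between the 5-OH and 7-OH and is the last free carbon of ring A once C8 is benzylated, it is a soft phenoxide carbon nucleophile. In one operation buffered fluoride strips three silyl ethers from a tris-silylated benzylic bromide, releases the quinone methide and lets C6 of the unprotected 8-benzylated (S)-pinocembrin add to it, giving the target directly.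

Key step: step 10

Remark: (2S)-pinocembrin, the natural enantiomer, is assumed to be commercially available; its C2 centre is the only stereocentre of the target and is carried through unchanged.

Ring letters: A, B, C are the benzo, phenyl and pyranone rings of the flavanone. D and E are the phenol rings of the C8 chain (D on the C8 CH2). F, G and H are the phenol rings of the C6 chain (F on the C6 CH2, H terminal). TBS = tert-butyldimethylsilyl.

**Step 1**
Reactants: 1 2-hydroxybenzyl alcohol
Product: 2 tert-butyl{2-[(tert-butyldimethylsilyloxy)methyl]phenoxy}dimethylsilane (bis-TBS ether of 1)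
Conditions: TBSCl (2.3 equiv), imidazole, DMF, rt
Reagents that add atoms: tert-butyldimethylsilyl chloride (TBSCl), CC(C)(C)[Si](C)(C)Cl
Why: Standard silyl ether formation under imidazole catalysis should cap both the phenol and the primary alcohol.

**Step 2**
Reactants: 2 bis-TBS ether of salicyl alcohol
Product: 3 [2-(bromomethyl)phenoxy](tert-butyl)dimethylsilane
Conditions: Ph3PBr2 (commercial, 1.1 equiv), CH2Cl2, 0 °C → rt
Reagents that add atoms: dibromotriphenylphosphorane (Ph3PBr2), BrP(Br)(c1ccccc1)(c1ccccc1)c1ccccc1
Why: Direct exchange of an alkyl silyl ether for bromide with Ph3PBr2 (oxyphosphonium formation, then SN2 by bromide) should touch only the benzylic ether, because the aryl silyl ether offers no sp3 carbon for substitution.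

**Step 3**
Reactants: 4 5-bromo-2-hydroxybenzyl alcohol
Product: 5 {4-bromo-2-[(tert-butyldimethylsilyloxy)methyl]phenoxy}(tert-butyl)dimethylsilane (bis-TBS ether of 4)
Conditions: TBSCl (2.3 equiv), imidazole, DMF, rt
Reagents that add atoms: tert-butyldimethylsilyl chloride (TBSCl), CC(C)(C)[Si](C)(C)Cl
Why: The same silyl ether formation as in step 1 should give the common aryl bromide building block for both chain-building couplings.

**Step 4**
Reactants: 5 bis-TBS aryl bromide
Product: 7 {4-(tert-butyldimethylsilyloxy)-3-[(tert-butyldimethylsilyloxy)methyl]phenyl}zinc chloride as a titrated THF stock solution, via aryllithium 6 (not isolated)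
Conditions: n-BuLi (1.05 equiv), THF, −78 °C; ZnCl2 (1.1 equiv, THF solution), −78 °C → rt; solution kept under argon, titrated with I2 and used in two portions
Reagents that add atoms: zinc dichloride (ZnCl2), Cl[Zn]Cl
Why: Bromine–lithium exchange para to the silyloxy group followed by transmetalation to zinc should give an arylzinc chloride that tolerates both silyl ethers and is stable enough in THF to be prepared once, on a scale that serves both Negishi couplings.

**Step 5**
Reactants: 7 arylzinc chloride stock solution; 3 2-(TBS-oxy)benzyl bromide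
Product: 8 tert-butyl{2-[(tert-butyldimethylsilyloxy)methyl]-4-[2-(tert-butyldimethylsilyloxy)benzyl]phenoxy}dimethylsilane (two-ring tris-TBS ether)
Conditions: 7 (1.2 equiv, THF solution), 3, Pd(PPh3)4 (cat.), THF, rt → 45 °C
Reagents that add atoms: none
Why: Negishi coupling of the arylzinc chloride with the benzylic bromide should form the diarylmethane under base-free conditions that leave all silyl ethers intact.

**Step 6**
Reactants: 8 two-ring tris-TBS ether
Product: 9 {2-(bromomethyl)-4-[2-(tert-butyldimethylsilyloxy)benzyl]phenoxy}(tert-butyl)dimethylsilane (two-ring benzylic bromide)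
Conditions: Ph3PBr2 (1.1 equiv), CH2Cl2, 0 °C → rt
Reagents that add atoms: dibromotriphenylphosphorane (Ph3PBr2), BrP(Br)(c1ccccc1)(c1ccccc1)c1ccccc1
Why: The same silyl ether to bromide exchange as in step 2 should convert only the benzylic CH2O–TBS group and keep both aryl silyl ethers.

**Step 7**
Reactants: 7 arylzinc chloride stock solution; 9 two-ring benzylic bromide
Product: 10 tert-butyl{2-[(tert-butyldimethylsilyloxy)methyl]-4-{2-(tert-butyldimethylsilyloxy)-5-[2-(tert-butyldimethylsilyloxy)benzyl]benzyl}phenoxy}dimethylsilane (three-ring tetrakis-TBS ether)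
Conditions: 7 (1.2 equiv, THF solution), 9, Pd(PPh3)4 (cat.), THF, rt → 45 °C
Reagents that add atoms: none
Why: A second Negishi coupling of the same arylzinc reagent with benzylic bromide 9 should add ring F para to its silyloxy group and complete the three-ring chain.

**Step 8**
Reactants: 10 three-ring tetrakis-TBS ether
Product: 11 {2-(bromomethyl)-4-{2-(tert-butyldimethylsilyloxy)-5-[2-(tert-butyldimethylsilyloxy)benzyl]benzyl}phenoxy}(tert-butyl)dimethylsilane (three-ring benzylic bromide)
Conditions: Ph3PBr2 (1.1 equiv), CH2Cl2, 0 °C → rt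
Reagents that add atoms: dibromotriphenylphosphorane (Ph3PBr2), BrP(Br)(c1ccccc1)(c1ccccc1)c1ccccc1
Why: The silyl ether to bromide exchange of steps 2 and 6 should again act only on the single benzylic silyl ether and arm ring F for the key step.

**Step 9**
Reactants: 12 (2S)-pinocembrin; 9 two-ring benzylic bromide
Product: 14 (2S)-5,7-dihydroxy-8-[2-hydroxy-5-(2-hydroxybenzyl)benzyl]-2-phenylchroman-4-one, via quinone methide 13 (not isolated)
Conditions: 12 (3 equiv), 9, TBAF, AcOH, THF, −20 °C → rt; chromatographic separation from the 6-isomer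
Reagents that add atoms: none
Why: Fluoride-triggered release of the ortho-quinone methide and Michael addition of the pinocembrin 7-phenoxide should give ortho-hydroxybenzylation of ring A; C6 and C8 both flank the 7-oxygen, so the site is not secured by the substrate and the 6-isomer is expected as a co-product, while the excess of 12 suppresses double alkylation and the buffered medium leaves C2 untouched.

**Step 10**
Reactants: 14 8-benzylated (S)-pinocembrin; 11 three-ring benzylic bromide
Product: 16 Sarmentosumin D, via quinone methide 15 (not isolated)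
Conditions: 14, 11 (1.2 equiv), TBAF, AcOH, dry THF, −20 °C → rt; aq. NH4Cl
Reagents that add atoms: none
Why: Fluoride removes the three aryl silyl groups of 11; the ring F phenoxide, ortho to the CH2Br group, expels bromide in a 1,4-elimination to give ortho-quinone methide 15, and the 7-phenoxide of 14, the only phenol acidic enough to be ionized in the acetate buffer, adds through C6 to the exocyclic CH2 in a Michael addition that rearomatizes both ring A and ring F. The closest known reaction type is the fluoride-triggered release of ortho-quinone methides from ortho-silyloxybenzyl halides, combined with the ortho-hydroxybenzylation of phloroglucinol-type flavanones by such methides. No ring is closed and no stereocentre is formed; the C2 centre is kept because the acetate-buffered medium at or below room temperature is too weakly basic for enolization at C3 and retro-oxa-Michael opening of ring C. The step needs C6 selectivity over oxygen alkylation and over the phenol rings D, E, G and H: C8 already carries its chain so C6 is the last free carbon of ring A, the side-chain phenols stay protonated and weakly nucleophilic, and adducts of 15 with acetate, bromide, fluoride or the 7-oxygen can re-form 15 whereas the C–C bond cannot.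

**Compound list**
1 | 2-hydroxybenzyl alcohol (salicyl alcohol) | OCc1ccccc1O | starting material
2 | tert-butyl{2-[(tert-butyldimethylsilyloxy)methyl]phenoxy}dimethylsilane | CC(C)(C)[Si](C)(C)OCc1ccccc1O[Si](C)(C)C(C)(C)C | intermediate
3 | [2-(bromomethyl)phenoxy](tert-butyl)dimethylsilane | CC(C)(C)[Si](C)(C)Oc1ccccc1CBr | intermediate
4 | 5-bromo-2-hydroxybenzyl alcohol | OCc1cc(Br)ccc1O | starting material
5 | {4-bromo-2-[(tert-butyldimethylsilyloxy)methyl]phenoxy}(tert-butyl)dimethylsilane | CC(C)(C)[Si](C)(C)OCc1cc(Br)ccc1O[Si](C)(C)C(C)(C)C | intermediate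
6 | aryllithium from 5 (Li in place of Br, formed in the flask) | [Li]c1ccc(O[Si](C)(C)C(C)(C)C)c(CO[Si](C)(C)C(C)(C)C)c1 | intermediate
7 | {4-(tert-butyldimethylsilyloxy)-3-[(tert-butyldimethylsilyloxy)methyl]phenyl}zinc chloride (arylzinc chloride, kept as a titrated THF stock solution) | Cl[Zn]c1ccc(O[Si](C)(C)C(C)(C)C)c(CO[Si](C)(C)C(C)(C)C)c1 | intermediate
8 | two-ring tris-TBS ether: tert-butyl{2-[(tert-butyldimethylsilyloxy)methyl]-4-[2-(tert-butyldimethylsilyloxy)benzyl]phenoxy}dimethylsilane | CC(C)(C)[Si](C)(C)OCc1cc(Cc2ccccc2O[Si](C)(C)C(C)(C)C)ccc1O[Si](C)(C)C(C)(C)C | intermediate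
9 | two-ring benzylic bromide: {2-(bromomethyl)-4-[2-(tert-butyldimethylsilyloxy)benzyl]phenoxy}(tert-butyl)dimethylsilane | BrCc1cc(Cc2ccccc2O[Si](C)(C)C(C)(C)C)ccc1O[Si](C)(C)C(C)(C)C | intermediate
10 | three-ring tetrakis-TBS ether: tert-butyl{2-[(tert-butyldimethylsilyloxy)methyl]-4-{2-(tert-butyldimethylsilyloxy)-5-[2-(tert-butyldimethylsilyloxy)benzyl]benzyl}phenoxy}dimethylsilane | CC(C)(C)[Si](C)(C)OCc1cc(Cc2cc(Cc3ccccc3O[Si](C)(C)C(C)(C)C)ccc2O[Si](C)(C)C(C)(C)C)ccc1O[Si](C)(C)C(C)(C)C | intermediate
11 | three-ring benzylic bromide: {2-(bromomethyl)-4-{2-(tert-butyldimethylsilyloxy)-5-[2-(tert-butyldimethylsilyloxy)benzyl]benzyl}phenoxy}(tert-butyl)dimethylsilane | BrCc1cc(Cc2cc(Cc3ccccc3O[Si](C)(C)C(C)(C)C)ccc2O[Si](C)(C)C(C)(C)C)ccc1O[Si](C)(C)C(C)(C)C | intermediate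
12 | (2S)-pinocembrin, (2S)-5,7-dihydroxy-2-phenylchroman-4-one | O=C1C[C@@H](c2ccccc2)Oc2cc(O)cc(O)c21 | starting material
13 | 4-(2-hydroxybenzyl)-6-methylenecyclohexa-2,4-dien-1-one (two-ring ortho-quinone methide, formed in the flask) | C=C1C=C(Cc2ccccc2O)C=CC1=O | intermediate
14 | (2S)-5,7-dihydroxy-8-[2-hydroxy-5-(2-hydroxybenzyl)benzyl]-2-phenylchroman-4-one | O=C1C[C@@H](c2ccccc2)Oc2c(Cc3cc(Cc4ccccc4O)ccc3O)c(O)cc(O)c21 | intermediate
15 | 4-[2-hydroxy-5-(2-hydroxybenzyl)benzyl]-6-methylenecyclohexa-2,4-dien-1-one (three-ring ortho-quinone methide, formed in the flask) | C=C1C=C(Cc2cc(Cc3ccccc3O)ccc2O)C=CC1=O | intermediate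
16 | Sarmentosumin D, (2S)-5,7-dihydroxy-6-{2-hydroxy-5-[2-hydroxy-5-(2-hydroxybenzyl)benzyl]benzyl}-8-[2-hydroxy-5-(2-hydroxybenzyl)benzyl]-2-phenylchroman-4-one | O=C1C[C@@H](c2ccccc2)Oc2c(Cc3cc(Cc4ccccc4O)ccc3O)c(O)c(Cc3cc(Cc4cc(Cc5ccccc5O)ccc4O)ccc3O)c(O)c21 | target

**Totals.** Total step count: 10. Longest linear sequence: 7 steps (steps 3, 4, 5, 6, 7, 8, 10; the branch through steps 1, 2, 5, 6, 7, 8, 10 is equally long).

**Steps most likely to fail**

Step 10 (key step). The quinone methide may be consumed by oxygen alkylation, by self-condensation with the freshly liberated side-chain phenols, or by water carried in with the fluoride source, before C6 of ring A captures it. The fallback sets out from 10 and 14 and switches from fluoride and phenoxide activation to Lewis-acid activation of a free salicyl alcohol. Global desilylation of 10 (TBAF, AcOH, THF) should give 2-hydroxy-5-[2-hydroxy-5-(2-hydroxybenzyl)benzyl]benzyl alcohol F1, which carries no leaving group and can be stored. Heating F1 with 14 and ZnCl2 in dioxane (ionization of the benzylic alcohol, Friedel–Crafts hydroxybenzylation of ring A at its only free carbon) comes back to the route at 16.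

Step 9. Attack at C6 instead of C8, and double alkylation, may erode the supply of 14, since both carbons are ortho to the 7-oxygen. The fallback sets out from 12 and blocks C6 before the chain is attached. Selective silylation of the non-chelated 7-OH (i-Pr3SiCl, imidazole, DMF, 0 °C) should give (2S)-5-hydroxy-2-phenyl-7-(triisopropylsilyloxy)chroman-4-one F2. Iodination ortho to the free chelated 5-OH (BnMe3N·ICl2, CaCO3, CH2Cl2–MeOH) should give (2S)-5-hydroxy-6-iodo-2-phenyl-7-(triisopropylsilyloxy)chroman-4-one F3. Coupling of F3 with 9 under the conditions of step 9 (TBAF, AcOH, THF), which also frees the 7-oxygen, can then occur only at C8 and should give (2S)-5,7-dihydroxy-8-[2-hydroxy-5-(2-hydroxybenzyl)benzyl]-6-iodo-2-phenylchroman-4-one F4. Hydrodeiodination (H2, Pd/C, NaOAc, EtOAc, rt) comes back to the route at 14.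

Step 8. The direct exchange on the tetra-silylated trimer may be accompanied by loss of aryl silyl groups or by ring bromination of the electron-rich silyloxyarenes. The fallback sets out from 10 and separates deprotection from activation. Mild acid (camphorsulfonic acid, MeOH, 0 °C) cleaves only the alkyl silyl ether and should give {2-(tert-butyldimethylsilyloxy)-5-{2-(tert-butyldimethylsilyloxy)-5-[2-(tert-butyldimethylsilyloxy)benzyl]benzyl}phenyl}methanol F5. An Appel reaction on F5 (CBr4, PPh3, CH2Cl2, 0 °C) comes back to the route at 11.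

**Further compounds**
F1 | step 10 | 2-hydroxy-5-[2-hydroxy-5-(2-hydroxybenzyl)benzyl]benzyl alcohol | OCc1cc(Cc2cc(Cc3ccccc3O)ccc2O)ccc1O
F2 | step 9 | (2S)-5-hydroxy-2-phenyl-7-(triisopropylsilyloxy)chroman-4-one | O=C1C[C@@H](c2ccccc2)Oc2cc(O[Si](C(C)C)(C(C)C)C(C)C)cc(O)c21
F3 | step 9 | (2S)-5-hydroxy-6-iodo-2-phenyl-7-(triisopropylsilyloxy)chroman-4-one | O=C1C[C@@H](c2ccccc2)Oc2cc(O[Si](C(C)C)(C(C)C)C(C)C)c(I)c(O)c21
F4 | step 9 | (2S)-5,7-dihydroxy-8-[2-hydroxy-5-(2-hydroxybenzyl)benzyl]-6-iodo-2-phenylchroman-4-one | O=C1C[C@@H](c2ccccc2)Oc2c(Cc3cc(Cc4ccccc4O)ccc3O)c(O)c(I)c(O)c21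
F5 | step 8 | {2-(tert-butyldimethylsilyloxy)-5-{2-(tert-butyldimethylsilyloxy)-5-[2-(tert-butyldimethylsilyloxy)benzyl]benzyl}phenyl}methanol | OCc1cc(Cc2cc(Cc3ccccc3O[Si](C)(C)C(C)(C)C)ccc2O[Si](C)(C)C(C)(C)C)ccc1O[Si](C)(C)C(C)(C)C
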